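The target is already there at the first readings, 95.2 % in the epsilon run at 0.250 h, and afterwards it drains into its isomer. How far that drain gets by the end is what we have to judge.

| flask | solid substrate | remark | time |
|---|---|---|---|
| eta | 0.34 mM | run made earlier |  |
| epsilon | 0.75 mM | run made earlier |  |
| flask | 0.50 mM |  | 6.0 h |

- eta (time / h: target / %, isomer of the product / %, solid substrate / %): 0.333: 90.6, 6.0, 0.1; 0.833: 85.5, 10.7, 0.1; 1.50: 79.1, 17.6, 0; 2.50: 71.4, 25.8, 0.7; 4.00: 59.2, 37.7, 0
- epsilon (time / h: target / %, isomer of the product / %, solid substrate / %): 0.250: 95.2, 3.8, 0.5; 0.500: 94.5, 4.9, 0.3; 1.00: 91.9, 6.8, 0; 2.00: 87.5, 11.2, 0.1; 4.00: 80.7, 17.5, 0.3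

(standard deviation of a reading: 0.3 percentage points)

1. share of target in target plus isomer of the product at 30 s
2. share of target in target plus isomer of the product at 6.0 h
3. which of target and isomer of the product there is more of at 6.0 h

- target is meant together with its crystals
- solid, in amounts per volume of the solution: crystals, solid substrate
- candidate steps: starting material -> intermediate; intermediate <-> target; intermediate <-> isomer of the product; crystals <-> target; solid substrate <-> starting material
- at the start none of the solid substrate is in solution

Reckoned in mM, c(isomer of the product) gains 0.0294 mM h⁻¹ between first and last reading in the eta run and 0.0274 mM h⁻¹ in the epsilon run, though the charges differ by a factor of 2.21. So we take one leak of 0.0284 mM h⁻¹, close to zero-order. Target and isomer together hold 96.9 % of the eta charge at its last reading, so what the isomer gains, the target loses.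

Two times then matter. One is 8.80 h for the flask: the parity time, half the charge divided by the leak, when target and isomer would stand equal. The other is the time asked, 6.0 h. Parity lies later, so we expect the target ahead, its share being one minus half the ratio of the two times: 65.9 %.

The forecast says 97.2 % (96 % to 98.5 %) at 30 s and 65 % (61 % to 68 %) at 6.0 h, with target ahead, reasoning that “crystals hold dissolved target at saturation, giving zero-order leakage to isomer”. Its late share lies slightly under ours.

The flask gives 97.1 % and 65.5 %, with target ahead, 63.9 % against 33.6 %.

    starting material → intermediate (k = 0.0277 s⁻¹)
    intermediate ⇌ target (K = 0.800, k = 0.0429 s⁻¹)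
    intermediate ⇌ isomer of the product (K = 24.0, k = 8.93 × 10⁻⁴ s⁻¹)
    crystals ⇌ target, rate k4*(cs4 - [target]) while solid is left; crystals form when [target] > cs4 (solubility = 0.0100 mM, k = 1.14 s⁻¹)
    solid substrate ⇌ starting material, rate k5*(cs5 - [starting material]) while solid is left; crystals form when [starting material] > cs5 (solubility = 0.350 mM, k = 0.0225 s⁻¹)

In the flask, crystals still stand at 61.9 % at 6.00 h, so the leak was still running at the time asked. The target leads there because of its low solubility: the same flask without it ends at a share of 3.23 % instead of 65.5 %, with the lead turned. For the neighbour charged with 2.0 mM, the same leak puts parity at 35.2 h and the isomer at 8.52 % of the charge at 6.0 h. The computed amount is 9.14 %.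

All runs were generated by integration with made-up constants, noise included.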